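Count in moles of starting material per mole of partner, so that time drops out of the runs.

| flask | starting material | partner | remark | time |
|---|---|---|---|---|
| zeta | 0.020 M | 0.0080 M (fed, over 15 s) | run made earlier; the fed solution adds 1.0 times the starting volume |  |
| gamma | 0.020 M | 0.018 M (fed, over 15 s) | run made earlier; the fed solution adds 1.0 times the starting volume |  |
| delta | 0.040 M | 0.012 M (fed, over 15 s) | run made earlier; the fed solution adds 1.0 times the starting volume |  |
| flask | 0.020 M | 0.0120 M (fed, over 15 s) | the fed solution adds 1.0 times the starting volume | 20 min |

| run | time / min | starting material / % | target / % |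
|---|---|---|---|
| zeta | 1.33 | 53.9 | 0 |
| zeta | 4.00 | 54.0 | 1.2 |
| zeta | 6.00 | 53.3 | 0 |
| zeta | 10.0 | 53.2 | 0 |
| zeta | 15.0 | 54.0 | 0 |
| zeta | 20.0 | 53.8 | 0 |
| zeta | 25.0 | 54.1 | 0.3 |
| gamma | 1.33 | 23.1 | 0.8 |
| gamma | 4.00 | 16.3 | 0.8 |
| gamma | 6.00 | 15.6 | 1.3 |
| gamma | 10.0 | 15.7 | 0.5 |
| gamma | 15.0 | 16.2 | 1.3 |
| gamma | 20.0 | 15.5 | 1.0 |
| gamma | 25.0 | 13.6 | 1.7 |
| delta | 2.00 | 59.9 | 0 |
| delta | 6.00 | 60.2 | 0 |
| delta | 12.0 | 61.0 | 0.7 |
| delta | 15.0 | 60.0 | 0 |
| delta | 25.0 | 58.1 | 2.3 |

(scatter of a reading: 1 percentage point)

* why nothing more happens at 20 min, or that something still does (the partner has run out first / forward and back rates have come level / it is still moving / all of the starting material has reacted)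
* how much of the starting material has reacted by 20 min
* amount of target if the flask were left three thousand times as long, in percent of the starting material charged

Read the starting-material column first. Zeta stands flat at 53.8 % from its first reading, and gamma stands at 15.5 % from its second. The loss per mole of partner is 1.16 in zeta and 0.939 in gamma, and delta, at about 59.8 %, gives 1.34, so no single ratio serves.

Compare zeta with gamma instead, since they share one charge of starting material. The marginal uptake, the starting material that one extra mole of partner removes between these two runs at 0.020 M of starting material, is 0.765.

Stepping from zeta to the flask's 0.0120 M, I reckon 38.4 % left, so 61.6 % reacted. That loss roughly equals the partner charge, so I take partner as the limiting reagent and commit to a stop set by it. The target column stays small, with 2.3 % in delta's last reading and 1.7 % in gamma's against a scatter of 1 percentage point, so I expect none to speak of later.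

The forecast says that forward and back rates have come level, with 64 % reacted and 60 % of target, since “the slow leak should finish”; I differ from it on the stop and on the target, and by 2.4 points on the conversion.

In the flask the partner has run out first, with 62.6 % reacted and 0 % of target, and with 0 % of the partner left against 37 % of the starting material.

    starting material + partner → side product A (k = 7.47 /M/s)
    starting material + target → side product B (k = 1.71 /M/s)
    starting material ⇌ intermediate (K = 0.150, k = 0.0219 /s)
    starting material + partner → target (k = 0.232 /M/s)
    crystals ⇌ target, rate k5*(cs5 - [target]) while solid is left; crystals form when [target] > cs5 (solubility = 0.840 mM, k = 0.0633 /s)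
    partner → decomposed reagent (k = 0.00416 /s)

Weigh the charges with care (partner (14 points), then starting material (12 points) for the same factor up or down); the clock matters little. At 0.0133 M of partner, the marginal uptake predicts a shift of 4.9 points in conversion, and the computed flask has moved by 5 points there.

In the neighbour flask with 0.0072 M of partner, the marginal uptake gives 56.8 % of starting material left. The computed neighbour holds 56.8 %, with 43.2 % reacted.

The runs are simulated with constants of no real substance; scatter was added.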